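**Retrosynthetic overview**

1. The strategy rests on ring A (C4a, C5–C8, C8a): its four contiguous oxygenated carbons C5–C8 are read as a folded acetate-type chain and cut at C7–C8 and C5–C6. C7 and C6 (with the C6 methoxy) come from methyl methoxyacetate; C8 and C5 are the benzyloxymethyl and ester substituents of a pre-formed ring C 4-pyranone in which the O1–C8a bond is already fixed.
2. Ring C (pyranone 7) is opened at O1–C2 (6-endo oxa-Michael onto an aryl ynone) and at C4–C4a (C-acylation of methyl 4-(benzyloxy)acetoacetate by 3-(3,4,5-trimethoxyphenyl)propioloyl chloride).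
3. The ynoyl unit comes from 5-iodo-1,2,3-trimethoxybenzene and propiolic acid (Sonogashira coupling).
4. Order of rings: ring B is bought, ring C is closed in step 4, ring A in step 5; methylation of the C5 and C7 hydroxyls and debenzylation at C8–O finish the target.

Key step: step 5

Assumption: compounds 1, 2, 5 and 8 are purchased, and flavone numbering (O1, C2 to C8a) is used for atom labels in all intermediates.

**Step 1**
Reactants: 1 5-iodo-1,2,3-trimethoxybenzene; 2 propiolic acid
Product: 3 3-(3,4,5-trimethoxyphenyl)prop-2-ynoic acid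
Conditions: Pd(PPh3)4 (cat.), DBU, DMSO, 35 °C; aq. HCl
Reagents that add atoms: none
Why: Copper-free Sonogashira coupling of an aryl iodide with the terminal C–H of propiolic acid, run near room temperature with an amidine base so that the carboxylate is retained and not lost by decarboxylation.

**Step 2**
Reactants: 3 3-(3,4,5-trimethoxyphenyl)prop-2-ynoic acid
Product: 4 3-(3,4,5-trimethoxyphenyl)prop-2-ynoyl chloride
Conditions: (COCl)2, DMF (cat.), CH2Cl2, 0 °C to rt; concentrate, use crude
Reagents that add atoms: oxalyl chloride, ClC(=O)C(=O)Cl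
Why: Acid chloride formation through the Vilsmeier-type chloroiminium species from DMF and oxalyl chloride, mild enough that addition of HCl across the triple bond should be avoided.

**Step 3**
Reactants: 5 methyl 4-(benzyloxy)-3-oxobutanoate; 4 3-(3,4,5-trimethoxyphenyl)prop-2-ynoyl chloride
Product: 6 methyl 2-[(benzyloxy)acetyl]-3-oxo-5-(3,4,5-trimethoxyphenyl)pent-4-ynoate
Conditions: MgCl2, pyridine, CH2Cl2, 0 °C to rt; cold 1 M HCl
Reagents that add atoms: none
Why: Soft enolization of the β-keto ester as its magnesium chelate and C-acylation at the doubly activated C2 by the acid chloride (chelation favours C- over O-acylation), the standard access to 2-acyl β-keto esters; any 7 already formed here is carried through step 4.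

**Step 4**
Reactants: 6 methyl 2-[(benzyloxy)acetyl]-3-oxo-5-(3,4,5-trimethoxyphenyl)pent-4-ynoate
Product: 7 methyl 2-[(benzyloxy)methyl]-4-oxo-6-(3,4,5-trimethoxyphenyl)-4H-pyran-3-carboxylate
Conditions: K2CO3, acetone, rt
Reagents that add atoms: none
Why: Intramolecular oxa-Michael addition (6-endo-dig) of the enolate oxygen of the benzyloxyacetyl ketone to the β-carbon of the aryl ynone, the classical γ-pyranone closure of acetylenic tricarbonyl compounds; the 5-exo mode would be anti-Michael, and the ketone enol oxygen should outcompete the ester carbonyl oxygen.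

**Step 5**
Reactants: 7 methyl 2-[(benzyloxy)methyl]-4-oxo-6-(3,4,5-trimethoxyphenyl)-4H-pyran-3-carboxylate; 8 methyl methoxyacetate
Product: 10 8-(benzyloxy)-5,7-dihydroxy-6-methoxy-2-(3,4,5-trimethoxyphenyl)-4H-chromen-4-one, via Claisen ketone 9 (not isolated)
Conditions: LiN(iPr)2 (1.05 equiv), THF, −78 °C; 8 (2.0 equiv), −78 to −20 °C; LiN(iPr)2 (3.2 equiv), −78 to 0 °C; AcOH
Reagents that add atoms: none
Why: Proposed new method: LiN(iPr)2 removes a proton from the C8 methylene of 7, which is vinylogous to both the C4 carbonyl and the C5 ester, and the dienolate is acylated at carbon by 8 in a crossed Claisen condensation (C7–C8 bond) with no free amide present to enolize 8, the LiOMe set free holding ketone 9 as its C8 enolate. The second charge of base then forms the C6 methoxymethylene enolate (a 1,3-dianion across C7), which attacks the C5 ester in a Dieckmann-type acyl substitution (C5–C6 bond, 6-exo-trig closure of the six-membered carbocycle); loss of methoxide and enolization of the cyclic triketone give aromatic ring A as its bis-phenoxide. The closest known reaction types are the lateral-carbanion Claisen then Dieckmann benzannulation of ortho-toluate esters to naphthalene-1,3-diols, the γ-acylation of 2-methyl-4-pyranone and 2-methylchromone anions, and Claisen cyclizations of pyranone-masked polyketo esters. No stereocentre is created, the centre at C8 of 9 being lost on aromatization. Regioselectivity is secured by the substrate: O1 is already bonded to C8a in ring C, so ring A cannot close onto the other oxygen, C6 can reach only the exocyclic ester carbon, and O-acylation of the dienolate by an ester is reversible whereas C-acylation is drained by deprotonation. The step needs C–H removal at C8 without Wittig rearrangement of the benzyl ether, which the enolate-type delocalization of the charge and the low temperature should ensure, and it delivers C8 as OBn, C6 as OMe and C5/C7 as free OH.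

**Step 6**
Reactants: 10 8-(benzyloxy)-5,7-dihydroxy-6-methoxy-2-(3,4,5-trimethoxyphenyl)-4H-chromen-4-one
Product: 11 8-(benzyloxy)-5,6,7-trimethoxy-2-(3,4,5-trimethoxyphenyl)-4H-chromen-4-one
Conditions: Me2SO4 (excess), K2CO3, acetone, reflux
Reagents that add atoms: dimethyl sulfate, COS(=O)(=O)OC
Why: Williamson-type O-methylation of both phenols; excess reagent and prolonged reflux are chosen so that the hydrogen-bonded C5 hydroxyl is alkylated as well as the flanked C7 hydroxyl, while the benzyl ether keeps C8–O distinct.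

**Step 7**
Reactants: 11 8-(benzyloxy)-5,6,7-trimethoxy-2-(3,4,5-trimethoxyphenyl)-4H-chromen-4-one
Product: 12 8-hydroxy-5,6,7-trimethoxy-2-(3,4,5-trimethoxyphenyl)-4H-chromen-4-one (8-hydroxy-5,6,7,3',4',5'-hexamethoxyflavone)
Conditions: H2 (1 atm), Pd/C, EtOAc–MeOH, rt
Reagents that add atoms: none
Why: Catalytic hydrogenolysis of the aryl benzyl ether frees the C8 hydroxyl; the methyl ethers are inert and the C2=C3 bond of the flavone is reduced much more slowly, so the reaction is stopped after uptake of one equivalent of hydrogen.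

**Compound list**

1 | 5-iodo-1,2,3-trimethoxybenzene | COc1cc(I)cc(OC)c1OC | starting material
2 | propiolic acid | OC(=O)C#C | starting material
3 | 3-(3,4,5-trimethoxyphenyl)prop-2-ynoic acid | COc1cc(C#CC(=O)O)cc(OC)c1OC | intermediate
4 | 3-(3,4,5-trimethoxyphenyl)prop-2-ynoyl chloride | COc1cc(C#CC(=O)Cl)cc(OC)c1OC | intermediate
5 | methyl 4-(benzyloxy)-3-oxobutanoate | COC(=O)CC(=O)COCc1ccccc1 | starting material
6 | methyl 2-[(benzyloxy)acetyl]-3-oxo-5-(3,4,5-trimethoxyphenyl)pent-4-ynoate | COC(=O)C(C(=O)COCc1ccccc1)C(=O)C#Cc1cc(OC)c(OC)c(OC)c1 | intermediate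
7 | methyl 2-[(benzyloxy)methyl]-4-oxo-6-(3,4,5-trimethoxyphenyl)-4H-pyran-3-carboxylate | COC(=O)c1c(COCc2ccccc2)oc(-c2cc(OC)c(OC)c(OC)c2)cc1=O | intermediate
8 | methyl methoxyacetate | COCC(=O)OC | starting material
9 | methyl 2-[1-(benzyloxy)-3-methoxy-2-oxopropyl]-4-oxo-6-(3,4,5-trimethoxyphenyl)-4H-pyran-3-carboxylate (racemic, not isolated) | COC(=O)c1c(C(OCc2ccccc2)C(=O)COC)oc(-c2cc(OC)c(OC)c(OC)c2)cc1=O | intermediate
10 | 8-(benzyloxy)-5,7-dihydroxy-6-methoxy-2-(3,4,5-trimethoxyphenyl)-4H-chromen-4-one | COc1cc(-c2cc(=O)c3c(O)c(OC)c(O)c(OCc4ccccc4)c3o2)cc(OC)c1OC | intermediate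
11 | 8-(benzyloxy)-5,6,7-trimethoxy-2-(3,4,5-trimethoxyphenyl)-4H-chromen-4-one | COc1cc(-c2cc(=O)c3c(OC)c(OC)c(OC)c(OCc4ccccc4)c3o2)cc(OC)c1OC | intermediate
12 | 8-hydroxy-5,6,7-trimethoxy-2-(3,4,5-trimethoxyphenyl)-4H-chromen-4-one | COc1cc(-c2cc(=O)c3c(OC)c(OC)c(OC)c(O)c3o2)cc(OC)c1OC | target

**Totals**

Total step count: 7. Longest linear sequence: 7 steps (1 → 3 → 4 → 6 → 7 → 10 → 11 → 12).

**Steps most likely to fail**

1. Step 5 (proposed new method). The ring closure may stall at the open-chain ketone because the C5 ester is deactivated by the adjacent delocalized enolate. The acylation may also stop early through proton transfer from the acidic Claisen product to unreacted dienolate, and methoxide may open the pyranone at C2. Fallback with known chemistry, setting out from 1 and returning at 12: ring A is taken from a commercial acetophenone and the C8 oxygen is introduced last.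
   - Iodine–magnesium exchange on 1 (iPrMgCl·LiCl, THF) and quenching with DMF would give 3,4,5-trimethoxybenzaldehyde F1.
   - Claisen–Schmidt condensation of F1 with commercial 1-(6-hydroxy-2,3,4-trimethoxyphenyl)ethan-1-one (KOH, EtOH) would give (E)-1-(6-hydroxy-2,3,4-trimethoxyphenyl)-3-(3,4,5-trimethoxyphenyl)prop-2-en-1-one F2.
   - Oxidative cyclization (cat. I2, DMSO, 120 °C) would give 5,6,7-trimethoxy-2-(3,4,5-trimethoxyphenyl)-4H-chromen-4-one F3.
   - Electrophilic bromination with NBS in DMF at C8, the only unsubstituted carbon of ring A, would give 8-bromo-5,6,7-trimethoxy-2-(3,4,5-trimethoxyphenyl)-4H-chromen-4-one F4.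
   - Miyaura borylation (B2pin2, PdCl2(dppf), KOAc, dioxane, 90 °C) would give 5,6,7-trimethoxy-8-(4,4,5,5-tetramethyl-1,3,2-dioxaborolan-2-yl)-2-(3,4,5-trimethoxyphenyl)-4H-chromen-4-one F5.
   - Oxidation of the C–B bond (NaBO3·4H2O, THF–water, rt) would give 12.

2. Step 3. Conjugate addition of the magnesium enolate or of pyridine to the ynoyl chloride, and oligomerization of this sensitive acid chloride, may outrun C-acylation. Fallback setting out from 3 and returning at 7: the alkyne is replaced by a β-chlorovinyl unit, and ring C is closed by vinylic substitution instead of alkyne addition.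
   - Hydrochlorination of 3 (LiCl, AcOH, 80 °C) would give (Z)-3-chloro-3-(3,4,5-trimethoxyphenyl)prop-2-enoic acid F6.
   - (COCl)2 with cat. DMF would give (Z)-3-chloro-3-(3,4,5-trimethoxyphenyl)prop-2-enoyl chloride F7.
   - C-acylation of 5 (MgCl2, pyridine, CH2Cl2) would give methyl (Z)-2-[(benzyloxy)acetyl]-5-chloro-3-oxo-5-(3,4,5-trimethoxyphenyl)pent-4-enoate F8.
   - Et3N in MeCN would then close ring C by addition–elimination of the enol oxygen at the chlorine-bearing carbon, giving 7.

3. Step 1. Decarboxylation of the arylpropiolate under palladium and base, followed by a second coupling to the diarylalkyne, may consume the product. Fallback setting out from 1 and returning at 3: the carboxyl group is introduced after the coupling.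
   - Sonogashira coupling of 1 with ethynyltrimethylsilane (PdCl2(PPh3)2, CuI, Et3N) would give trimethyl[(3,4,5-trimethoxyphenyl)ethynyl]silane F9.
   - K2CO3 in MeOH would give 5-ethynyl-1,2,3-trimethoxybenzene F10.
   - Deprotonation with n-BuLi (THF, −78 °C) and carboxylation with CO2 would give 3 after acidification.

**Further compounds**

F1 | step 5 | 3,4,5-trimethoxybenzaldehyde | COc1cc(C=O)cc(OC)c1OC
F2 | step 5 | (E)-1-(6-hydroxy-2,3,4-trimethoxyphenyl)-3-(3,4,5-trimethoxyphenyl)prop-2-en-1-one | COc1cc(/C=C/C(=O)c2c(O)cc(OC)c(OC)c2OC)cc(OC)c1OC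
F3 | step 5 | 5,6,7-trimethoxy-2-(3,4,5-trimethoxyphenyl)-4H-chromen-4-one | COc1cc(-c2cc(=O)c3c(OC)c(OC)c(OC)cc3o2)cc(OC)c1OC
F4 | step 5 | 8-bromo-5,6,7-trimethoxy-2-(3,4,5-trimethoxyphenyl)-4H-chromen-4-one | COc1cc(-c2cc(=O)c3c(OC)c(OC)c(OC)c(Br)c3o2)cc(OC)c1OC
F5 | step 5 | 5,6,7-trimethoxy-8-(4,4,5,5-tetramethyl-1,3,2-dioxaborolan-2-yl)-2-(3,4,5-trimethoxyphenyl)-4H-chromen-4-one | COc1cc(-c2cc(=O)c3c(OC)c(OC)c(OC)c(B4OC(C)(C)C(C)(C)O4)c3o2)cc(OC)c1OC
F6 | step 3 | (Z)-3-chloro-3-(3,4,5-trimethoxyphenyl)prop-2-enoic acid | COc1cc(/C(Cl)=C/C(=O)O)cc(OC)c1OC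
F7 | step 3 | (Z)-3-chloro-3-(3,4,5-trimethoxyphenyl)prop-2-enoyl chloride | COc1cc(/C(Cl)=C/C(=O)Cl)cc(OC)c1OC
F8 | step 3 | methyl (Z)-2-[(benzyloxy)acetyl]-5-chloro-3-oxo-5-(3,4,5-trimethoxyphenyl)pent-4-enoate | COC(=O)C(C(=O)COCc1ccccc1)C(=O)/C=C(\Cl)c1cc(OC)c(OC)c(OC)c1
F9 | step 1 | trimethyl[(3,4,5-trimethoxyphenyl)ethynyl]silane | COc1cc(C#C[Si](C)(C)C)cc(OC)c1OC
F10 | step 1 | 5-ethynyl-1,2,3-trimethoxybenzene | COc1cc(C#C)cc(OC)c1OC
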